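The route rests on cutting C3–C3a of the dihydrobenzofuran in thought and reattaching the benzo carbon to the exocyclic carbonyl carbon, which turns the target core into a flavanone. The feature exploited is that C3 bears both C3a of the benzo ring and an acyl carbon, next to the O1–C2(aryl) unit. In one operation, an oxidative 1,2-shift of the benzo carbon from C4 to C3 contracts the pyranone to the dihydrofuran, sets C3 trans to C2 and delivers C4 as a methyl ester. The precursor is an (S)-6-bromoflavanone whose C2 aryl group is deactivated as a 2-nitrobenzenesulfonate, a sulfonate that thiolate later removes without strong base.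

Key step: step 3

Assumption: the (S,S) antipode of the diene ligand is taken to give the 2S flavanone, by analogy with its facial preference on cyclic enones; the configuration of 4 is to be confirmed (anomalous dispersion of the bromide) before it is carried on, and the (R,R) ligand is used if the sense proves opposite.

Remark: once the 4-hydroxyphenyl group at C2 is a phenoxide, it can expel O1 through a para-quinone methide, and a carbonyl group at C3 makes that opening irreversible. The sulfonate is therefore one that leaves under thiol-buffered conditions (an alkanesulfonate would need hot hydroxide). It is exchanged for benzyl before any strong base or organometallic reagent is used, and the route ends with a neutral hydrogenolysis.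

Step 1
Reactants: 1 4-(4,4,5,5-tetramethyl-1,3,2-dioxaborolan-2-yl)phenol
Product: 2 4-(4,4,5,5-tetramethyl-1,3,2-dioxaborolan-2-yl)phenyl 2-nitrobenzenesulfonate
Conditions: 2-nitrobenzenesulfonyl chloride (1.1 equiv), Et3N (1.5 equiv), CH2Cl2, 0 °C to rt
Reagents that add atoms: 2-nitrobenzenesulfonyl chloride, O=[N+]([O-])c1ccccc1S(=O)(=O)Cl
Why: O-sulfonylation of a phenol with a sulfonyl chloride and an amine base; the pinacol boronate is inert to these conditions and no stereocentre is involved.

Step 2
Reactants: 2 4-(4,4,5,5-tetramethyl-1,3,2-dioxaborolan-2-yl)phenyl 2-nitrobenzenesulfonate; 3 6-bromochromone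
Product: 4 (2S)-6-bromo-2-[4-(2-nitrophenylsulfonyloxy)phenyl]chroman-4-one
Conditions: [RhCl(C2H4)2]2 (2.5 mol %), (S,S)-Ph-bod* [(1S,4S)-2,5-diphenylbicyclo[2.2.2]octa-2,5-diene] (5.5 mol %), K3PO4 (0.5 equiv), 2 (2 equiv), toluene/H2O 10:1, 50 °C
Reagents that add atoms: none
Why: Hayashi–Miyaura conjugate addition, in which the aryl group passes from boron to monovalent rhodium and adds to C2 of the chromone on the enone face selected by the C2-symmetric diene, setting C2 as S; the weak base and two-phase medium should limit retro-oxa-Michael opening of the product and hydrolysis of the sulfonate, and the aryl bromide is inert to rhodium here.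

Step 3
Reactants: 4 (2S)-6-bromo-2-[4-(2-nitrophenylsulfonyloxy)phenyl]chroman-4-one
Product: 7 methyl (2S,3S)-5-bromo-2-[4-(2-nitrophenylsulfonyloxy)phenyl]-2,3-dihydro-1-benzofuran-3-carboxylate, via methyl enol ether 5 (not isolated), via trans C3 iodane 6 (not isolated)
Conditions: PhI(OAc)2 (1.3 equiv), HC(OMe)3 (10 equiv), conc. H2SO4 (2 equiv), MeOH, 0 °C to rt
Reagents that add atoms: methanol, CO; trimethyl orthoformate, COC(OC)OC (either delivers the OCH3 of the ester)
Why: Acid and orthoformate convert the C4 ketone into its ketal and the methyl enol ether 5, which the trivalent-iodine electrophile attacks at C3 on the face away from the C2 aryl group, and methanol capture of the oxocarbenium ion gives the 2,3-trans iodane 6 with the C3–I bond equatorial and antiperiplanar to C4–C4a. As iodobenzene leaves, C4a shifts from C4 to C3 through a bridged, phenonium-like transition state, forming C3–C3a, and the dimethoxycarbenium ion left at the old C4 collapses to the methyl ester. The closest known reaction type is the oxidative ring contraction of flavanones to methyl trans-2-aryl-2,3-dihydrobenzofuran-3-carboxylates by PhI(OAc)2 or Tl(NO3)3 in acidic methanol with orthoformate, a cyclic case of the oxidative 1,2-aryl shift that turns aryl ketones into arylacetic esters. The five-membered ring is closed by ring contraction and not by cyclisation: ipso attack of C4a on C3 (a 3-exo-tet bridging) makes the new bond and cleavage of C4–C4a completes the shift. The new stereocentre C3 is controlled by C2, since anti iodination followed by invertive displacement places the ester trans to the aryl group, which is also the more stable arrangement, while no bond to C2 is broken. The step needs benzo-carbon migration to outrun the 2,3-shift of the C2 aryl group (isoflavone), dehydrogenation to the flavone and benzylic ionisation at C2; the ortho oxygen makes C4a the better migrating carbon, and the strongly withdrawing nitrobenzenesulfonate makes the C2 aryl group a poor migrating group and a poor cation stabiliser.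

Step 4
Reactants: 7 methyl (2S,3S)-5-bromo-2-[4-(2-nitrophenylsulfonyloxy)phenyl]-2,3-dihydro-1-benzofuran-3-carboxylate
Product: 8 methyl (2S,3S)-5-bromo-2-(4-hydroxyphenyl)-2,3-dihydro-1-benzofuran-3-carboxylate
Conditions: PhSH (2.5 equiv), K2CO3 (1.5 equiv), MeCN, rt
Reagents that add atoms: none
Why: Nucleophilic aromatic ipso substitution of the nitro-activated sulfonyl ring by thiolate (the reaction used to remove nosyl groups) releases SO2 and the phenol, which the excess thiol keeps protonated so that no quinone-methide opening of O1–C2 can start; ester, bromide and both stereocentres are not touched.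

Step 5
Reactants: 8 methyl (2S,3S)-5-bromo-2-(4-hydroxyphenyl)-2,3-dihydro-1-benzofuran-3-carboxylate
Product: 9 methyl (2S,3S)-2-[4-(benzyloxy)phenyl]-5-bromo-2,3-dihydro-1-benzofuran-3-carboxylate
Conditions: BnBr (1.2 equiv), K2CO3 (2 equiv), acetone, 50 °C
Reagents that add atoms: benzyl bromide, BrCc1ccccc1
Why: Williamson ether synthesis with a mild carbonate base, the phenoxide being trapped by benzyl bromide as it forms; O-alkylation of 2-(4-hydroxyaryl)dihydrobenzofuran-3-carboxylates under such conditions is standard, and trans remains the stable arrangement at C3.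

Step 6
Reactants: 9 methyl (2S,3S)-2-[4-(benzyloxy)phenyl]-5-bromo-2,3-dihydro-1-benzofuran-3-carboxylate; 10 methyl acrylate
Product: 11 methyl (2S,3S)-2-[4-(benzyloxy)phenyl]-5-[(E)-3-methoxy-3-oxoprop-1-en-1-yl]-2,3-dihydro-1-benzofuran-3-carboxylate
Conditions: Pd2(dba)3 (1.5 mol %), [(t-Bu)3PH]BF4 (6 mol %), Cy2NMe (1.3 equiv), 10 (1.5 equiv), dioxane, 70 °C
Reagents that add atoms: none
Why: Mizoroki–Heck reaction of the electron-rich aryl bromide with an acrylate under mild bulky-phosphine and amine-base conditions should give the E cinnamate; the amine does not open the ring now that the phenol is an ether, and any exchange at C3 returns the trans isomer.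

Step 7
Reactants: 11 methyl (2S,3S)-2-[4-(benzyloxy)phenyl]-5-[(E)-3-methoxy-3-oxoprop-1-en-1-yl]-2,3-dihydro-1-benzofuran-3-carboxylate
Product: 12 (2S,3S)-2-[4-(benzyloxy)phenyl]-N-methoxy-5-{(E)-3-[methoxy(methyl)amino]-3-oxoprop-1-en-1-yl}-N-methyl-2,3-dihydro-1-benzofuran-3-carboxamide
Conditions: MeNH(OMe)·HCl (6 equiv), i-PrMgCl (12 equiv), THF, −20 °C; then 11, −20 to 0 °C
Reagents that add atoms: N,O-dimethylhydroxylamine hydrochloride, CNOC.Cl
Why: Aminolysis of both esters by the preformed chloromagnesium amide of N,O-dimethylhydroxylamine (Weinreb amide formation from esters) at low temperature; the amide attacks the ester carbonyls and not the β-carbon of the cinnamate, and enolisation at C3, if any, returns the trans isomer.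

Step 8
Reactants: 13 4-bromoresorcinol
Product: 14 2,4-bis(benzyloxy)-1-bromobenzene
Conditions: BnBr (2.3 equiv), K2CO3 (3 equiv), DMF, rt to 50 °C
Reagents that add atoms: benzyl bromide, BrCc1ccccc1
Why: Double Williamson etherification of the two phenols; no stereocentre is involved.

Step 9
Reactants: 12 (2S,3S)-2-[4-(benzyloxy)phenyl]-N-methoxy-5-{(E)-3-[methoxy(methyl)amino]-3-oxoprop-1-en-1-yl}-N-methyl-2,3-dihydro-1-benzofuran-3-carboxamide; 14 2,4-bis(benzyloxy)-1-bromobenzene
Product: 16 (E)-1-[2,4-bis(benzyloxy)phenyl]-3-[(2S,3S)-3-[2,4-bis(benzyloxy)benzoyl]-2-[4-(benzyloxy)phenyl]-2,3-dihydro-1-benzofuran-5-yl]prop-2-en-1-one, via aryllithium 15 (not isolated)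
Conditions: 14 (3.2 equiv), n-BuLi (3.0 equiv), THF, −78 °C; then 12, −78 to −40 °C; 1 M HCl quench
Reagents that add atoms: none
Why: Bromine–lithium exchange gives the ortho-alkoxy-stabilised aryllithium 15, which adds once to each N-methoxy-N-methylamide (Weinreb ketone synthesis, 1,2-addition at the cinnamoyl amide) to give chelated tetrahedral adducts that release both ketones only on quench; 12 carries no aryl halide or sulfonate that could interfere, and C2 and C3 take no part.

Step 10
Reactants: 16 (E)-1-[2,4-bis(benzyloxy)phenyl]-3-[(2S,3S)-3-[2,4-bis(benzyloxy)benzoyl]-2-[4-(benzyloxy)phenyl]-2,3-dihydro-1-benzofuran-5-yl]prop-2-en-1-one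
Product: 17 1-(2,4-dihydroxyphenyl)-3-[(2S,3S)-3-(2,4-dihydroxybenzoyl)-2-(4-hydroxyphenyl)-2,3-dihydro-1-benzofuran-5-yl]propan-1-one (CNP0136359.1)
Conditions: H2 (1 atm), 10% Pd/C, EtOAc/MeOH, rt, stopped at full debenzylation
Reagents that add atoms: none
Why: Heterogeneous hydrogenation over Pd/C saturates the chalcone C=C and cleaves the five benzyl aryl ethers by hydrogenolysis under neutral conditions, so the base-sensitive free 4-hydroxyphenyl group appears only in the last flask; the ortho-hydroxyaryl ketones and the cyclic C2–O1 ether should react far more slowly than primary benzyl ethers at 1 atm.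

Compound list
1 | 4-(4,4,5,5-tetramethyl-1,3,2-dioxaborolan-2-yl)phenol | CC1(C)OB(OC1(C)C)c1ccc(O)cc1 | starting material
2 | 4-(4,4,5,5-tetramethyl-1,3,2-dioxaborolan-2-yl)phenyl 2-nitrobenzenesulfonate | CC1(C)OB(OC1(C)C)c1ccc(OS(=O)(=O)c2ccccc2[N+](=O)[O-])cc1 | intermediate
3 | 6-bromochromone | O=c1ccoc2ccc(Br)cc12 | starting material
4 | (2S)-6-bromo-2-[4-(2-nitrophenylsulfonyloxy)phenyl]chroman-4-one | Brc1ccc2c(c1)C(=O)C[C@@H](c1ccc(OS(=O)(=O)c3ccccc3[N+](=O)[O-])cc1)O2 | intermediate (precursor of the key step)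
5 | (2S)-6-bromo-4-methoxy-2-[4-(2-nitrophenylsulfonyloxy)phenyl]-2H-chromene | Brc1ccc2c(c1)C(OC)=C[C@@H](c1ccc(OS(=O)(=O)c3ccccc3[N+](=O)[O-])cc1)O2 | intermediate (not isolated)
6 | acetoxy{(2R,3R)-6-bromo-4,4-dimethoxy-2-[4-(2-nitrophenylsulfonyloxy)phenyl]chroman-3-yl}(phenyl)-λ3-iodane, 2,3-trans, drawn with acetate as the second ligand on iodine (C2 has the same spatial arrangement as in 4; its descriptor changes because C3 now carries iodine) | Brc1ccc2c(c1)C(OC)(OC)[C@H](I(OC(C)=O)c1ccccc1)[C@@H](c1ccc(OS(=O)(=O)c3ccccc3[N+](=O)[O-])cc1)O2 | intermediate (not isolated)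
7 | methyl (2S,3S)-5-bromo-2-[4-(2-nitrophenylsulfonyloxy)phenyl]-2,3-dihydro-1-benzofuran-3-carboxylate | Brc1ccc2c(c1)[C@H](C(=O)OC)[C@@H](c1ccc(OS(=O)(=O)c3ccccc3[N+](=O)[O-])cc1)O2 | intermediate (product of the key step)
8 | methyl (2S,3S)-5-bromo-2-(4-hydroxyphenyl)-2,3-dihydro-1-benzofuran-3-carboxylate | Brc1ccc2c(c1)[C@H](C(=O)OC)[C@@H](c1ccc(O)cc1)O2 | intermediate
9 | methyl (2S,3S)-2-[4-(benzyloxy)phenyl]-5-bromo-2,3-dihydro-1-benzofuran-3-carboxylate | Brc1ccc2c(c1)[C@H](C(=O)OC)[C@@H](c1ccc(OCc3ccccc3)cc1)O2 | intermediate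
10 | methyl acrylate | C=CC(=O)OC | starting material
11 | methyl (2S,3S)-2-[4-(benzyloxy)phenyl]-5-[(E)-3-methoxy-3-oxoprop-1-en-1-yl]-2,3-dihydro-1-benzofuran-3-carboxylate | COC(=O)/C=C/c1ccc2c(c1)[C@H](C(=O)OC)[C@@H](c1ccc(OCc3ccccc3)cc1)O2 | intermediate
12 | (2S,3S)-2-[4-(benzyloxy)phenyl]-N-methoxy-5-{(E)-3-[methoxy(methyl)amino]-3-oxoprop-1-en-1-yl}-N-methyl-2,3-dihydro-1-benzofuran-3-carboxamide | CON(C)C(=O)/C=C/c1ccc2c(c1)[C@H](C(=O)N(C)OC)[C@@H](c1ccc(OCc3ccccc3)cc1)O2 | intermediate
13 | 4-bromoresorcinol | Oc1ccc(Br)c(O)c1 | starting material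
14 | 2,4-bis(benzyloxy)-1-bromobenzene | Brc1ccc(OCc2ccccc2)cc1OCc1ccccc1 | intermediate
15 | [2,4-bis(benzyloxy)phenyl]lithium | [Li]c1ccc(OCc2ccccc2)cc1OCc1ccccc1 | intermediate (not isolated)
16 | (E)-1-[2,4-bis(benzyloxy)phenyl]-3-[(2S,3S)-3-[2,4-bis(benzyloxy)benzoyl]-2-[4-(benzyloxy)phenyl]-2,3-dihydro-1-benzofuran-5-yl]prop-2-en-1-one | O=C(/C=C/c1ccc2c(c1)[C@H](C(=O)c1ccc(OCc3ccccc3)cc1OCc1ccccc1)[C@@H](c1ccc(OCc3ccccc3)cc1)O2)c1ccc(OCc2ccccc2)cc1OCc1ccccc1 | intermediate
17 | 1-(2,4-dihydroxyphenyl)-3-[(2S,3S)-3-(2,4-dihydroxybenzoyl)-2-(4-hydroxyphenyl)-2,3-dihydro-1-benzofuran-5-yl]propan-1-one | O=C(CCc1ccc2c(c1)[C@H](C(=O)c1ccc(O)cc1O)[C@@H](c1ccc(O)cc1)O2)c1ccc(O)cc1O | target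

Total step count: 10. Longest linear sequence: 9 (steps 1 to 7, 9 and 10).

Steps most likely to fail

Step 3. The ring contraction may lose out to migration of the C2 aryl group, to dehydrogenation or to simple α-methoxylation, or the acid may erode C2 by reversible ring opening. The fallback makes the same C3–C3a bond by a Wolff ring contraction and sets out from 4. The lithium enolate [LiN(SiMe3)2, THF, −78 °C, held cold against retro-oxa-Michael opening] would be acylated with CF3CO2CH2CF3 to (2S)-6-bromo-2-[4-(2-nitrophenylsulfonyloxy)phenyl]-3-(trifluoroacetyl)chroman-4-one F1. Detrifluoroacetylative diazo transfer (MsN3, Et3N, MeCN/H2O) would give (2R)-6-bromo-3-diazo-2-[4-(2-nitrophenylsulfonyloxy)phenyl]chroman-4-one F2, which has the same spatial arrangement at C2 as 4. Thermal or PhCO2Ag-promoted Wolff rearrangement in MeOH shifts C4a to the carbene carbon and traps the ketene as the methyl ester. This gives 7 together with its cis epimer methyl (2S,3R)-5-bromo-2-[4-(2-nitrophenylsulfonyloxy)phenyl]-2,3-dihydro-1-benzofuran-3-carboxylate F3. Equilibration with DBU in CH2Cl2 would converge the mixture on the trans ester, and the route is rejoined at 7.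

Step 9. The aryllithium may deprotonate C3 or degrade the hindered C3 amide instead of adding, or the double addition may stop halfway. The fallback forms both ketones under neutral conditions by Liebeskind–Srogl coupling and sets out from 11. Saponification (LiOH, THF/H2O, rt, safe now that the phenol is an ether) would give (2S,3S)-2-[4-(benzyloxy)phenyl]-5-[(E)-2-carboxyethenyl]-2,3-dihydro-1-benzofuran-3-carboxylic acid F4. Conversion through the bis(acid chloride) [(COCl)2, cat. DMF; then PhSH, pyridine, −20 °C] would give S-phenyl (2S,3S)-2-[4-(benzyloxy)phenyl]-5-[(E)-3-oxo-3-(phenylsulfanyl)prop-1-en-1-yl]-2,3-dihydro-1-benzofuran-3-carbothioate F5. This would be coupled with [2,4-bis(benzyloxy)phenyl]boronic acid F6, made from 14 through 15 by borylation with B(OiPr)3 and acidic work-up. The coupling uses Pd2(dba)3, tri(2-furyl)phosphine and copper thiophene-2-carboxylate [Cu(O2C-C4H3S)] in THF at 50 °C, and the route is rejoined at 16.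

Step 2. The pinacol boronate may transfer its aryl group slowly, the facial selectivity may be poor, or base may open the product to the chalcone. The fallback replaces asymmetric induction by resolution and sets out from 2 and 3. Addition without a chiral ligand ([Rh(OH)(cod)]2, dioxane/H2O, 50 °C) would give racemic 6-bromo-2-[4-(2-nitrophenylsulfonyloxy)phenyl]chroman-4-one F7. Preparative chromatography on a chiral stationary phase would deliver the (S)-enantiomer, which enters the route at 4. The (2R)-6-bromo-2-[4-(2-nitrophenylsulfonyloxy)phenyl]chroman-4-one F8 would be racemised with mild base through the 2'-hydroxychalcone and recycled.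

Further compounds
F1 | step 3 | (2S)-6-bromo-2-[4-(2-nitrophenylsulfonyloxy)phenyl]-3-(trifluoroacetyl)chroman-4-one (C3 unassigned) | Brc1ccc2c(c1)C(=O)C(C(=O)C(F)(F)F)[C@@H](c1ccc(OS(=O)(=O)c3ccccc3[N+](=O)[O-])cc1)O2
F2 | step 3 | (2R)-6-bromo-3-diazo-2-[4-(2-nitrophenylsulfonyloxy)phenyl]chroman-4-one | Brc1ccc2c(c1)C(=O)C(=[N+]=[N-])[C@@H](c1ccc(OS(=O)(=O)c3ccccc3[N+](=O)[O-])cc1)O2
F3 | step 3 | methyl (2S,3R)-5-bromo-2-[4-(2-nitrophenylsulfonyloxy)phenyl]-2,3-dihydro-1-benzofuran-3-carboxylate | Brc1ccc2c(c1)[C@@H](C(=O)OC)[C@@H](c1ccc(OS(=O)(=O)c3ccccc3[N+](=O)[O-])cc1)O2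
F4 | step 9 | (2S,3S)-2-[4-(benzyloxy)phenyl]-5-[(E)-2-carboxyethenyl]-2,3-dihydro-1-benzofuran-3-carboxylic acid | OC(=O)/C=C/c1ccc2c(c1)[C@H](C(=O)O)[C@@H](c1ccc(OCc3ccccc3)cc1)O2
F5 | step 9 | S-phenyl (2S,3S)-2-[4-(benzyloxy)phenyl]-5-[(E)-3-oxo-3-(phenylsulfanyl)prop-1-en-1-yl]-2,3-dihydro-1-benzofuran-3-carbothioate | O=C(/C=C/c1ccc2c(c1)[C@H](C(=O)Sc1ccccc1)[C@@H](c1ccc(OCc3ccccc3)cc1)O2)Sc1ccccc1
F6 | step 9 | [2,4-bis(benzyloxy)phenyl]boronic acid | OB(O)c1ccc(OCc2ccccc2)cc1OCc1ccccc1
F7 | step 2 | racemic 6-bromo-2-[4-(2-nitrophenylsulfonyloxy)phenyl]chroman-4-one | Brc1ccc2c(c1)C(=O)CC(c1ccc(OS(=O)(=O)c3ccccc3[N+](=O)[O-])cc1)O2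
F8 | step 2 | (2R)-6-bromo-2-[4-(2-nitrophenylsulfonyloxy)phenyl]chroman-4-one | Brc1ccc2c(c1)C(=O)C[C@H](c1ccc(OS(=O)(=O)c3ccccc3[N+](=O)[O-])cc1)O2
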